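## Retrosynthetic overview
- The free 3'-OH is unmasked last by hydrogenolysis of the 3'-O-benzyl flavone.
- Ring C (the 4-pyrone) is the only ring built. It is closed by forming O1–C2 and then dehydrogenating, in an oxidative cyclisation of a 2'-hydroxychalcone.
- The key C–C bond (C2–C3 of the flavone) comes from an intermolecular Claisen–Schmidt aldol condensation. The partners are 2'-hydroxy-3',4',5',6'-tetramethoxyacetophenone and O-benzylisovanillin.
- The acetophenone comes from pentamethoxybenzene by Friedel–Crafts acylation with ortho-demethylation. Pentamethoxybenzene comes from 1,5-dibromo-2,3,4-trimethoxybenzene, and that from 1,2,3-trimethoxybenzene.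
- Rings A and B are bought as benzenes, so ring C is the last and only ring formed.

Assumption: the target has no stereocentre or stereoaxis, so there is no enantiomer to control. The only stereoelement in the route is the E-alkene of 11, which step 6 consumes. Compounds 10, 12 and 13 are transient racemates. Numbers follow the forward route.

## Route

Step 1
Reactants: 1 1,2,3-trimethoxybenzene
Product: 3 1,5-dibromo-2,3,4-trimethoxybenzene, via 1-bromo-2,3,4-trimethoxybenzene 2 (not isolated)
Conditions: NBS (2.1 equiv), MeCN, 0 °C → rt (40 °C to finish), 16 h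
Reagents that add atoms: N-bromosuccinimide, O=C1CCC(=O)N1Br
Why: Electrophilic aromatic bromination goes twice at the positions ortho/para to the outer methoxy groups (C4, then C6), the remaining C–H between two bromines is much less reactive, and any dibromide isomer would converge on the same pentamethoxybenzene.

Step 2
Reactants: 3 1,5-dibromo-2,3,4-trimethoxybenzene
Product: 5 pentamethoxybenzene, via 1-bromo-2,3,4,5-tetramethoxybenzene 4 (not isolated)
Conditions: NaOMe (30 % in MeOH, 8 equiv), CuBr (0.2 equiv), DMF, 110 °C, N2, 12–16 h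
Reagents that add atoms: sodium methoxide, [Na+].[O-]C
Why: The copper(I)-catalysed Ullmann-type methoxylation replaces both bromides, each of which has only one ortho substituent, and concentrated methoxide with DMF as co-solvent keeps hydrodebromination low.

Step 3
Reactants: 5 pentamethoxybenzene
Product: 7 1-(2-hydroxy-3,4,5,6-tetramethoxyphenyl)ethan-1-one, via 1-(2,3,4,5,6-pentamethoxyphenyl)ethan-1-one 6 (not isolated)
Conditions: AcCl (1.5 equiv), AlCl3 (2.5 equiv), Et2O, 0 °C → rt, 24 h; then ice/2 M HCl
Reagents that add atoms: acetyl chloride, CC(=O)Cl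
Why: Friedel–Crafts acylation at the only free ring position is followed by chelation-directed AlCl3 cleavage of a methoxy group ortho to the new carbonyl, and because the two ortho methoxy groups are equivalent by symmetry only one hydroxyketone can form.

Step 4
Reactants: 8 isovanillin (3-hydroxy-4-methoxybenzaldehyde)
Product: 9 3-(benzyloxy)-4-methoxybenzaldehyde
Conditions: BnBr (1.1 equiv), K2CO3 (1.5 equiv), DMF, rt → 50 °C, 6 h
Reagents that add atoms: benzyl bromide, BrCc1ccccc1
Why: Williamson ether synthesis on the single phenol masks it, so the aldehyde is not deactivated as a phenoxide in the aldol step.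

Step 5
Reactants: 7 1-(2-hydroxy-3,4,5,6-tetramethoxyphenyl)ethan-1-one; 9 3-(benzyloxy)-4-methoxybenzaldehyde
Product: 11 (E)-3-[3-(benzyloxy)-4-methoxyphenyl]-1-(2-hydroxy-3,4,5,6-tetramethoxyphenyl)prop-2-en-1-one, via racemic β-hydroxyketone 10 (not isolated)
Conditions: KOH (50 % aq, 10 equiv), EtOH, rt, 48 h; then 2 M HCl, 0 °C
Reagents that add atoms: none
Why: In this Claisen–Schmidt crossed aldol condensation the methyl ketone is the only enolisable partner and the aldehyde the only good electrophile, and E1cB loss of water from the aldol gives the conjugated E-enone.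

Step 6
Reactants: 11 (E)-3-[3-(benzyloxy)-4-methoxyphenyl]-1-(2-hydroxy-3,4,5,6-tetramethoxyphenyl)prop-2-en-1-one
Product: 14 2-[3-(benzyloxy)-4-methoxyphenyl]-5,6,7,8-tetramethoxy-4H-chromen-4-one, via racemic flavanone 12 (not isolated), via racemic 3-iodoflavanone 13 (not isolated)
Conditions: I2 (0.1 equiv), DMSO, 125 °C, 3 h; aq Na2S2O3 work-up
Reagents that add atoms: none
Why: In this I2/DMSO oxidative cyclisation the phenol closes by oxa-Michael addition, α-iodination and loss of HI then give the aromatic 4-pyrone, and DMSO reoxidises HI to I2 so the acid stays too dilute to attack the benzyl or 5-methoxy ethers.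

Step 7
Reactants: 14 2-[3-(benzyloxy)-4-methoxyphenyl]-5,6,7,8-tetramethoxy-4H-chromen-4-one
Product: 15 3'-demethylnobiletin, 2-(3-hydroxy-4-methoxyphenyl)-5,6,7,8-tetramethoxy-4H-chromen-4-one
Conditions: H2 (1 atm), 10 % Pd/C, EtOAc/MeOH 1:1, rt, 4–6 h
Reagents that add atoms: none
Why: Catalytic hydrogenolysis cleaves only the benzylic C–O bond, because aryl methyl ethers and the aromatic pyrone C2=C3/C=O are inert at 1 atm and rt.

## Compound list
1 | 1,2,3-trimethoxybenzene | COc1cccc(OC)c1OC | starting material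
2 | 1-bromo-2,3,4-trimethoxybenzene (not isolated) | COc1ccc(Br)c(OC)c1OC | intermediate
3 | 1,5-dibromo-2,3,4-trimethoxybenzene | COc1c(Br)cc(Br)c(OC)c1OC | intermediate
4 | 1-bromo-2,3,4,5-tetramethoxybenzene (not isolated) | COc1cc(Br)c(OC)c(OC)c1OC | intermediate
5 | pentamethoxybenzene | COc1cc(OC)c(OC)c(OC)c1OC | intermediate
6 | 1-(2,3,4,5,6-pentamethoxyphenyl)ethan-1-one (not isolated) | CC(=O)c1c(OC)c(OC)c(OC)c(OC)c1OC | intermediate
7 | 1-(2-hydroxy-3,4,5,6-tetramethoxyphenyl)ethan-1-one | CC(=O)c1c(O)c(OC)c(OC)c(OC)c1OC | intermediate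
8 | isovanillin (3-hydroxy-4-methoxybenzaldehyde) | COc1ccc(C=O)cc1O | starting material
9 | 3-(benzyloxy)-4-methoxybenzaldehyde | COc1ccc(C=O)cc1OCc1ccccc1 | intermediate
10 | 3-[3-(benzyloxy)-4-methoxyphenyl]-3-hydroxy-1-(2-hydroxy-3,4,5,6-tetramethoxyphenyl)propan-1-one (racemic, not isolated) | COc1ccc(C(O)CC(=O)c2c(O)c(OC)c(OC)c(OC)c2OC)cc1OCc1ccccc1 | intermediate
11 | (E)-3-[3-(benzyloxy)-4-methoxyphenyl]-1-(2-hydroxy-3,4,5,6-tetramethoxyphenyl)prop-2-en-1-one | COc1ccc(/C=C/C(=O)c2c(O)c(OC)c(OC)c(OC)c2OC)cc1OCc1ccccc1 | intermediate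
12 | 2-[3-(benzyloxy)-4-methoxyphenyl]-5,6,7,8-tetramethoxychroman-4-one (racemic, not isolated) | COc1ccc(C2CC(=O)c3c(OC)c(OC)c(OC)c(OC)c3O2)cc1OCc1ccccc1 | intermediate
13 | 2-[3-(benzyloxy)-4-methoxyphenyl]-3-iodo-5,6,7,8-tetramethoxychroman-4-one (racemic, relative configuration irrelevant, not isolated) | COc1ccc(C2Oc3c(OC)c(OC)c(OC)c(OC)c3C(=O)C2I)cc1OCc1ccccc1 | intermediate
14 | 2-[3-(benzyloxy)-4-methoxyphenyl]-5,6,7,8-tetramethoxy-4H-chromen-4-one | COc1ccc(-c2cc(=O)c3c(OC)c(OC)c(OC)c(OC)c3o2)cc1OCc1ccccc1 | intermediate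
15 | 3'-demethylnobiletin (achiral) | COc1ccc(-c2cc(=O)c3c(OC)c(OC)c(OC)c(OC)c3o2)cc1O | target

## Summary
Total step count: 7.
Longest linear sequence: 6 (steps 1, 2, 3, 5, 6, 7). Step 4 is the side branch.

## Three steps most likely to fail

**Step 2, double Ullmann methoxylation.** The risks are hydrodebromination and a stalled second exchange on a very electron-rich ring.
- The fallback sets out from 3 and comes back at 5. It installs oxygen through boron instead of copper.
- Double Miyaura borylation (B2pin2, Pd(dppf)Cl2, KOAc, dioxane, 90 °C) gives 2,2'-(4,5,6-trimethoxy-1,3-phenylene)bis(4,4,5,5-tetramethyl-1,3,2-dioxaborolane) F1.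
- Oxidation with H2O2/NaOH in THF at 0 °C gives 4,5,6-trimethoxybenzene-1,3-diol F2.
- This air-sensitive diol is methylated at once (MeI, K2CO3, acetone, reflux) to 5.

**Step 3, Friedel–Crafts acylation with mono-demethylation.** The risks are AlCl3 cleaving a crowded inner methoxy group or cleaving both ortho groups.
- The fallback sets out from 5 and comes back at 7. It separates the two events and avoids electrophilic substitution.
- Directed ortho-lithiation of the C–H between two methoxy groups (n-BuLi, THF, 0 °C) gives (2,3,4,5,6-pentamethoxyphenyl)lithium F3.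
- Acylation with N-methoxy-N-methylacetamide (−78 °C → rt, NH4Cl quench) gives ketone 6, which is now isolated.
- BCl3 (1.1 equiv, CH2Cl2, −78 → 0 °C) then removes exactly one carbonyl-chelated ortho methyl to give 7.

**Step 6, I2/DMSO oxidative cyclisation.** The risks are HI-induced loss of the 5-O-methyl or the benzyl group, and stalling at the flavanone.
- The fallback sets out from 9, with 7 as partner, and comes back at 14. It carries the B-ring carbon at the acid oxidation level, so no dehydrogenation is needed.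
- Pinnick oxidation of 9 (NaClO2, NaH2PO4, 2-methylbut-2-ene, t-BuOH/H2O) gives 3-(benzyloxy)-4-methoxybenzoic acid F4.
- Oxalyl chloride with catalytic DMF in CH2Cl2 gives 3-(benzyloxy)-4-methoxybenzoyl chloride F5.
- The dianion of 7 (LiHMDS, 3.2 equiv, THF, −78 °C) is C-acylated by F5 in an intermolecular Claisen condensation. The product is 1-[3-(benzyloxy)-4-methoxyphenyl]-3-(2-hydroxy-3,4,5,6-tetramethoxyphenyl)propane-1,3-dione F6.
- Cyclodehydration (catalytic H2SO4, AcOH, 90 °C, 1 h) gives 14.

## Further compounds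
F1 | step 2 | 2,2'-(4,5,6-trimethoxy-1,3-phenylene)bis(4,4,5,5-tetramethyl-1,3,2-dioxaborolane) | COc1c(B2OC(C)(C)C(C)(C)O2)cc(B2OC(C)(C)C(C)(C)O2)c(OC)c1OC
F2 | step 2 | 4,5,6-trimethoxybenzene-1,3-diol | COc1c(O)cc(O)c(OC)c1OC
F3 | step 3 | (2,3,4,5,6-pentamethoxyphenyl)lithium | [Li]c1c(OC)c(OC)c(OC)c(OC)c1OC
F4 | step 6 | 3-(benzyloxy)-4-methoxybenzoic acid | COc1ccc(C(=O)O)cc1OCc1ccccc1
F5 | step 6 | 3-(benzyloxy)-4-methoxybenzoyl chloride | COc1ccc(C(=O)Cl)cc1OCc1ccccc1
F6 | step 6 | 1-[3-(benzyloxy)-4-methoxyphenyl]-3-(2-hydroxy-3,4,5,6-tetramethoxyphenyl)propane-1,3-dione | COc1ccc(C(=O)CC(=O)c2c(O)c(OC)c(OC)c(OC)c2OC)cc1OCc1ccccc1
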